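**Plan**

Numbering used here: C1 = CH–OAc, C2 = its ring CH2, C3 = quaternary carbon bearing the lactone CH2 (C4), C6 = lactone C=O, C7=C8 = ring alkene, C9 = CH–OH, C10 = furfuryl CH, C16 = ring ketone, C17 = its CH2, C18 = quaternary C–CH3, C19 = CH–CH3, C20 = central CH; ring A = C1-C2-C3-C20-C18-C19, ring B = C3-C7-C8-C9-C10-C20, ring C = the furan-fused cycloheptanone, ring D = the lactone.
Retrosynthetic cuts, in order: C9–OH (from the C9 enone); C7=C8 (from an allyl carboxylate on C7); furan C3–C16 (ring C); lactone O–C6 (ring D); then C1–C19 and C3–C20 together (rings A and B), which opens the core to one acyclic enal–enone–vinyl chain; that chain is cut at C3–C7 (malonate + ynal), C7–C8 (malonate + bromo ketone) and C10=C20 (Knoevenagel).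
Enabling feature: C1 carries oxygen and its neighbour C19 a methyl group, the retron of a 6-exo ketyl–olefin closure onto a vinyl group on C18; C1–C2–C3 is a latent enal whose β-carbon C3 lies next to C20, the β-carbon of a C9 enone. One enal can therefore act first as β-acceptor (C3–C20, ring B) and then, after protonation, as ketyl (C1–C19, ring A).
Forward order of rings: ring B then ring A (one SmI2 operation), ring D (lactonisation), ring C (Friedel–Crafts acylation of the furan); the furan comes from commercial 1-(furan-2-yl)propan-2-one.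
Stereochemistry: C18 from ethyl (R)-3-hydroxybutanoate by two Fráter–Seebach alkylations (the carbinol centre is erased when it becomes the vinyl group); C3, C20, C10, C1 and C19 arise in the key step under chair-transition-state and Felkin-type control from C18; C9 by axial hydride delivery to the enone.

Key step: step 11

Remark on the chemistry: the enal 16 may form as an E/Z mixture; both isomers should lead to the same ring B intermediate. The C7 diester is no stereocentre until lactonisation.

**Route**

Step 1
Reactants: 1 ethyl (R)-3-hydroxybutanoate; 2 tert-butyl bromoacetate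
Product: 3 ethyl (2R,3R)-2-(2-tert-butoxy-2-oxoethyl)-3-hydroxybutanoate
Conditions: LiN(iPr)2 (2.2 equiv), THF, −78 to −20 °C; then 2, DMPU, −78 to −20 °C
Reagents that add atoms: none
Why: Fráter–Seebach alkylation: the lithium-chelated alkoxide enolate of the β-hydroxy ester should react with the bromoacetate on the face anti to the carbinol methyl group, which sets the new α-centre (2R) from the existing (3R)-carbinol.

Step 2
Reactants: 3 ethyl (2R,3R)-2-(2-tert-butoxy-2-oxoethyl)-3-hydroxybutanoate
Product: 4 ethyl (2S,3R)-2-(2-tert-butoxy-2-oxoethyl)-3-hydroxy-2-methylbutanoate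
Conditions: LiN(iPr)2 (2.2 equiv), THF, −78 to −20 °C; then MeI, DMPU, −78 to 0 °C
Reagents that add atoms: iodomethane, CI
Why: Second Fráter–Seebach alkylation: iodomethane should again enter anti to the carbinol methyl group, so the order of the two alkylations fixes the quaternary centre that becomes C18.

Step 3
Reactants: 4 ethyl (2S,3R)-2-(2-tert-butoxy-2-oxoethyl)-3-hydroxy-2-methylbutanoate
Product: 5 4-tert-butyl 1-ethyl (2S)-2-ethenyl-2-methylbutanedioate
Conditions: Burgess reagent, PhMe, 70 °C
Reagents that add atoms: none
Why: Burgess dehydration (syn-elimination of the sulfamate) can only run towards the methyl group because the other neighbour is quaternary, which turns the auxiliary carbinol into the vinyl group.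

Step 4
Reactants: 5 4-tert-butyl 1-ethyl (2S)-2-ethenyl-2-methylbutanedioate
Product: 6 tert-butyl (3S)-3-formyl-3-methylpent-4-enoate
Conditions: iBu2AlH (1.1 equiv), CH2Cl2, −78 °C
Reagents that add atoms: none
Why: Partial ester reduction with iBu2AlH: the tetrahedral aluminate of the α-quaternary ethyl ester should persist at −78 °C and release the aldehyde on work-up, while the tert-butyl ester is too hindered to react.

Step 5
Reactants: 6 tert-butyl (3S)-3-formyl-3-methylpent-4-enoate; 7 1-(furan-2-yl)propan-2-one
Product: 8 tert-butyl (3S,4E)-3-ethenyl-5-(furan-2-yl)-3-methyl-6-oxohept-4-enoate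
Conditions: piperidine (cat.), AcOH (cat.), PhMe, reflux, Dean–Stark
Reagents that add atoms: none
Why: Knoevenagel condensation of the doubly activated furfuryl CH2 of 7 with the non-enolisable aldehyde 6 should give the α-furyl enone with the acetyl group trans to the bulky quaternary substituent (E).

Step 6
Reactants: 8 tert-butyl (3S,4E)-3-ethenyl-5-(furan-2-yl)-3-methyl-6-oxohept-4-enoate
Product: 10 tert-butyl (3S,4E)-7-bromo-3-ethenyl-5-(furan-2-yl)-3-methyl-6-oxohept-4-enoate, via silyl dienol ether 9 (not isolated)
Conditions: LiN(SiMe3)2, Me3SiCl, THF, −78 °C; then NBS, THF, −78 °C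
Reagents that add atoms: chlorotrimethylsilane, C[Si](C)(C)Cl (silyl group of 9 only); N-bromosuccinimide, O=C1CCC(=O)N1Br
Why: Regiospecific silyl enol ether formation at the only enolisable position (the methyl ketone) and electrophilic bromination of this electron-rich alkene, which should be faster than attack on the furan at −78 °C, give the bromomethyl ketone.

Step 7
Reactants: 10 tert-butyl (3S,4E)-7-bromo-3-ethenyl-5-(furan-2-yl)-3-methyl-6-oxohept-4-enoate; 11 diallyl malonate
Product: 12 diallyl 2-[(3E,5S)-7-tert-butoxy-5-ethenyl-3-(furan-2-yl)-5-methyl-2,7-dioxohept-3-en-1-yl]propanedioate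
Conditions: NaH, 11, THF, 0 °C; then 10, 0 °C to rt
Reagents that add atoms: none
Why: Malonic ester alkylation: SN2 displacement of the reactive α-bromo ketone by the sodium enolate of 11 forms C7–C8, and closure of the product anion onto the enone would be 5-endo-trig and is not expected.

Step 8
Reactants: 13 but-2-yne-1,4-diol
Product: 14 4-[(tert-butyldimethylsilyl)oxy]but-2-yn-1-ol
Conditions: NaH (1.0 equiv), THF, 0 °C; then tBuMe2SiCl
Reagents that add atoms: tert-butyldimethylsilyl chloride, CC(C)(C)[Si](C)(C)Cl
Why: Monosilylation of the symmetrical diol through its sparingly soluble monosodium alkoxide (silyl ether formation).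

Step 9
Reactants: 14 4-[(tert-butyldimethylsilyl)oxy]but-2-yn-1-ol
Product: 15 4-[(tert-butyldimethylsilyl)oxy]but-2-ynal
Conditions: MnO2, CH2Cl2, rt
Reagents that add atoms: none
Why: Oxidation of the propargylic alcohol to the ynal with activated MnO2, which leaves the silyl ether untouched.

Step 10
Reactants: 12 diallyl 2-[(3E,5S)-7-tert-butoxy-5-ethenyl-3-(furan-2-yl)-5-methyl-2,7-dioxohept-3-en-1-yl]propanedioate; 15 4-[(tert-butyldimethylsilyl)oxy]but-2-ynal
Product: 16 diallyl 2-[(2Z)-1-[(tert-butyldimethylsilyl)oxy]-4-oxobut-2-en-2-yl]-2-[(3E,5S)-7-tert-butoxy-5-ethenyl-3-(furan-2-yl)-5-methyl-2,7-dioxohept-3-en-1-yl]propanedioate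
Conditions: Cs2CO3 (0.2 equiv), MeCN, 0 °C
Reagents that add atoms: none
Why: Base-catalysed Michael addition of the tertiary malonate carbanion to the ynal (conjugate addition to an activated alkyne) should form C3–C7 and the β,β-disubstituted enal in one step.

Step 11
Reactants: 16 diallyl 2-[(2Z)-1-[(tert-butyldimethylsilyl)oxy]-4-oxobut-2-en-2-yl]-2-[(3E,5S)-7-tert-butoxy-5-ethenyl-3-(furan-2-yl)-5-methyl-2,7-dioxohept-3-en-1-yl]propanedioate
Product: 18 trans-fused bicyclic hydroxy ketone (rings A and B closed; C1–OH, C19–CH3, C3–CH2OTBS, C7(CO2allyl)2, C9=O, C10-(2-furyl), C18(CH3)(CH2CO2tBu); stereocentres as in 26), via ring B keto aldehyde 17 (not isolated)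
Conditions: SmI2 (5 equiv), HMPA (20 equiv), tBuOH (4 equiv), THF (0.005 M), −78 to −20 °C
Reagents that add atoms: none
Why: Proposed new method: one-electron reduction of the cross-conjugated α-furyl enone (or of the enal) by SmI2–HMPA gives a ketyl-type radical anion whose C20 terminus adds 6-exo-trig to the enal β-carbon C3 (ring B, C3–C20), a second electron gives the bis-enolate, tBuOH releases the saturated aldehyde, and its ketyl then closes ring A by 6-exo-trig attack of C1 on the internal vinyl carbon C19, the primary radical so formed being reduced and protonated to the C19 methyl group. The closest known reaction types are the reductive β,β-coupling of tethered Michael acceptors (SmI2, cathodic or tin-ketyl hydrodimerisation-type cyclisation) and the SmI2–HMPA ketyl–olefin cyclisation, but their union through a single enal that serves first as β-acceptor and then as ketyl precursor is without precedent. Ring B should close through a chair in which the C18-bearing arm on C20 and the exocyclic enal carbon C2 are equatorial and CH2OTBS is axial, which sets C3 and C20 as required for the trans A/B fusion, and the face of C20 is chosen relative to C18 by a Felkin-type arrangement with the bulky CH2CO2tBu arm anti to the incoming C3 and the methyl group inside. C10 is set by protonation of the samarium enolate and stays epimerisable next to the C9 ketone, so the equatorial furyl isomer should prevail. In the ring A chair the samarium-bound oxygen on C1 is equatorial to avoid the axial CH2OTBS on C3 and the vinyl CH2 is equatorial, which gives the trans, diequatorial C1–OH and C19–CH3. The step needs the aldehyde to be reduced only after C3–C20 exists (secured because C1 stays masked as enal and then enolate until protonation), pinacol-type C1–C9 coupling to be slower than the β,β-coupling of the two conjugated systems, and the C9 ketone, whose ketyl cannot reach the equatorially held vinyl group, to survive at low temperature.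

Step 12
Reactants: 18 trans-fused bicyclic hydroxy ketone
Product: 19 C1 acetate of 18
Conditions: Ac2O, DMAP (cat.), pyridine, CH2Cl2, rt
Reagents that add atoms: acetic anhydride, CC(=O)OC(C)=O
Why: Acylation (DMAP catalysis) of the only free hydroxyl group, the equatorial secondary alcohol at C1.

Step 13
Reactants: 19 C1 acetate of 18
Product: 21 ring D lactone (C4–O–C6 closed; axial allyl ester kept on C7; tert-butyl ester kept), via hydroxy diester 20 (not isolated)
Conditions: HF·pyridine, pyridine, THF, 0 to 40 °C
Reagents that add atoms: none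
Why: Fluoride-mediated desilylation frees the axial CH2OH on C3, which should lactonise (5-exo-trig transesterification) onto the cis-disposed equatorial allyl ester at C7, closing ring D and leaving the axial allyl ester.

Step 14
Reactants: 21 ring D lactone tert-butyl ester
Product: 22 C16 carboxylic acid of 21
Conditions: CF3CO2H, CH2Cl2, 0 °C
Reagents that add atoms: none
Why: Acidolysis of the tert-butyl ester (E1 loss of isobutene) should free the C16 acid without touching the acetate, the allyl ester or the lactone.

Step 15
Reactants: 22 C16 carboxylic acid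
Product: 24 tetracyclic diketone (ring C closed between furan C3 and C16; allyl ester still on C7), via acid chloride 23 (not isolated)
Conditions: (COCl)2, DMF (cat.), CH2Cl2, 0 °C; then SnCl4, CH2Cl2 (0.005 M), −78 °C
Reagents that add atoms: oxalyl chloride, O=C(Cl)C(=O)Cl (chlorine of 23 only)
Why: Intramolecular Friedel–Crafts acylation of the furan at its 3-position, the only ring position the tether can reach, closes the seven-membered ring C, and C10 (α to the C9 ketone) can equilibrate to the trans B/C fusion.

Step 16
Reactants: 24 tetracyclic diketone with allyl ester on C7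
Product: 25 C9 enone (C7=C8 in place; 9-oxo analogue of the target)
Conditions: Pd(OAc)2 (10 mol %), PPh3 (10 mol %), MeCN, 80 °C
Reagents that add atoms: none
Why: Tsuji decarboxylation–dehydrogenation: ionisation of the allyl ester by palladium, loss of CO2 and β-hydride elimination from the lactone enolate towards C8 (C3 is quaternary) should install the C7=C8 alkene.

Step 17
Reactants: 25 C9 enone
Product: 26 target (CNP0182929.2)
Conditions: NaBH4, CeCl3·7H2O, MeOH, −78 °C
Reagents that add atoms: none
Why: Luche reduction: 1,2-hydride delivery to the more electrophilic ene-dione carbonyl at C9 from the axial direction should give the pseudo-equatorial alcohol trans to the C10–furan bond, leaving the furyl ketone and the esters.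

**Compound list**

1 | ethyl (R)-3-hydroxybutanoate | CCOC(=O)C[C@@H](C)O | starting material
2 | tert-butyl bromoacetate | BrCC(=O)OC(C)(C)C | starting material
3 | ethyl (2R,3R)-2-(2-tert-butoxy-2-oxoethyl)-3-hydroxybutanoate | CCOC(=O)[C@H](CC(=O)OC(C)(C)C)[C@@H](C)O | intermediate
4 | ethyl (2S,3R)-2-(2-tert-butoxy-2-oxoethyl)-3-hydroxy-2-methylbutanoate | CCOC(=O)[C@@](C)(CC(=O)OC(C)(C)C)[C@@H](C)O | intermediate
5 | 4-tert-butyl 1-ethyl (2S)-2-ethenyl-2-methylbutanedioate | CCOC(=O)[C@@](C)(CC(=O)OC(C)(C)C)C=C | intermediate
6 | tert-butyl (3S)-3-formyl-3-methylpent-4-enoate | CC(C)(C)OC(=O)C[C@@](C)(C=C)C=O | intermediate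
7 | 1-(furan-2-yl)propan-2-one | CC(=O)Cc1ccco1 | starting material
8 | tert-butyl (3S,4E)-3-ethenyl-5-(furan-2-yl)-3-methyl-6-oxohept-4-enoate | CC(=O)/C(c1ccco1)=C/[C@](C)(C=C)CC(=O)OC(C)(C)C | intermediate
9 | trimethylsilyl dienol ether of 8 (silyloxy diene on the former methyl ketone; 3S, enone geometry of 8 kept) | C=C(O[Si](C)(C)C)/C(c1ccco1)=C/[C@](C)(C=C)CC(=O)OC(C)(C)C | intermediate (not isolated)
10 | tert-butyl (3S,4E)-7-bromo-3-ethenyl-5-(furan-2-yl)-3-methyl-6-oxohept-4-enoate | BrCC(=O)/C(c1ccco1)=C/[C@](C)(C=C)CC(=O)OC(C)(C)C | intermediate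
11 | diallyl malonate (diprop-2-enyl propanedioate) | C=CCOC(=O)CC(=O)OCC=C | starting material
12 | diallyl 2-[(3E,5S)-7-tert-butoxy-5-ethenyl-3-(furan-2-yl)-5-methyl-2,7-dioxohept-3-en-1-yl]propanedioate | C=CCOC(=O)C(CC(=O)/C(c1ccco1)=C/[C@](C)(C=C)CC(=O)OC(C)(C)C)C(=O)OCC=C | intermediate
13 | but-2-yne-1,4-diol | OCC#CCO | starting material
14 | 4-[(tert-butyldimethylsilyl)oxy]but-2-yn-1-ol | OCC#CCO[Si](C)(C)C(C)(C)C | intermediate
15 | 4-[(tert-butyldimethylsilyl)oxy]but-2-ynal | O=CC#CCO[Si](C)(C)C(C)(C)C | intermediate
16 | diallyl 2-[(2Z)-1-[(tert-butyldimethylsilyl)oxy]-4-oxobut-2-en-2-yl]-2-[(3E,5S)-7-tert-butoxy-5-ethenyl-3-(furan-2-yl)-5-methyl-2,7-dioxohept-3-en-1-yl]propanedioate | O=C/C=C(\CO[Si](C)(C)C(C)(C)C)C(CC(=O)/C(c1ccco1)=C/[C@](C)(C=C)CC(=O)OC(C)(C)C)(C(=O)OCC=C)C(=O)OCC=C | intermediate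
17 | ring B keto aldehyde: cyclohexanone with C7(CO2allyl)2, C3(CH2OTBS)(CH2CHO), C10-(2-furyl) and C20-[C18(CH3)(vinyl)CH2CO2tBu]; C3, C10, C18, C20 as in 26 | O=CC[C@@]1(CO[Si](C)(C)C(C)(C)C)C(C(=O)OCC=C)(C(=O)OCC=C)CC(=O)[C@@H](c2ccco2)[C@@H]1[C@](C)(C=C)CC(=O)OC(C)(C)C | intermediate (not isolated)
18 | trans-fused bicyclic hydroxy ketone (rings A and B): C1–OH and C19–CH3 trans and equatorial, C3–CH2OTBS and C18–CH3 axial on one face, H-20 on the other, C10 furyl equatorial, C7(CO2allyl)2, C18–CH2CO2tBu | O[C@H]1C[C@@]2(CO[Si](C)(C)C(C)(C)C)C(C(=O)OCC=C)(C(=O)OCC=C)CC(=O)[C@@H](c3ccco3)[C@@H]2[C@@](C)(CC(=O)OC(C)(C)C)[C@@H]1C | intermediate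
19 | C1 acetate of 18 | CC(=O)O[C@H]1C[C@@]2(CO[Si](C)(C)C(C)(C)C)C(C(=O)OCC=C)(C(=O)OCC=C)CC(=O)[C@@H](c3ccco3)[C@@H]2[C@@](C)(CC(=O)OC(C)(C)C)[C@@H]1C | intermediate
20 | hydroxy diester (19 without the silyl group, free CH2OH on C3) | CC(=O)O[C@H]1C[C@@]2(CO)C(C(=O)OCC=C)(C(=O)OCC=C)CC(=O)[C@@H](c3ccco3)[C@@H]2[C@@](C)(CC(=O)OC(C)(C)C)[C@@H]1C | intermediate (not isolated)
21 | ring D lactone: γ-lactone C3–C4–O–C6(=O)–C7 cis-fused to ring B, allyl ester on C7 trans to C4, tert-butyl ester on C17 | CC(=O)O[C@H]1C[C@@]23COC(=O)[C@]2(C(=O)OCC=C)CC(=O)[C@@H](c2ccco2)[C@@H]3[C@@](C)(CC(=O)OC(C)(C)C)[C@@H]1C | intermediate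
22 | C16 carboxylic acid of 21 | CC(=O)O[C@H]1C[C@@]23COC(=O)[C@]2(C(=O)OCC=C)CC(=O)[C@@H](c2ccco2)[C@@H]3[C@@](C)(CC(=O)O)[C@@H]1C | intermediate
23 | C16 acid chloride of 22 | CC(=O)O[C@H]1C[C@@]23COC(=O)[C@]2(C(=O)OCC=C)CC(=O)[C@@H](c2ccco2)[C@@H]3[C@@](C)(CC(=O)Cl)[C@@H]1C | intermediate (not isolated)
24 | tetracyclic diketone: ring C closed (furan C3–C16 ketone), C9 ketone, saturated lactone with allyl ester on C7; other centres as in 26 | CC(=O)O[C@H]1C[C@@]23COC(=O)[C@]2(C(=O)OCC=C)CC(=O)[C@H]2c4occc4C(=O)C[C@@](C)([C@@H]1C)[C@@H]23 | intermediate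
25 | 9-oxo analogue of the target (C7=C8 enone-lactone) | CC(=O)O[C@H]1C[C@@]23COC(=O)C2=CC(=O)[C@H]2c4occc4C(=O)C[C@@](C)([C@@H]1C)[C@@H]23 | intermediate
26 | CNP0182929.2 | CC(=O)O[C@H]1C[C@@]23COC(=O)C2=C[C@H](O)[C@H]2c4occc4C(=O)C[C@@](C)([C@@H]1C)[C@@H]23 | target

**Step count and risks**

Total: 17 steps. Longest linear sequence: 15 steps (1 to 26 through steps 1–7 and 10–17).

Step 11 (proposed new method). What may go wrong: two-electron reduction of the enal or pinacol-type coupling of C1 with C9 before the C3–C20 bond forms, over-reduction of the C9 ketone, and weak facial control at C20 by the acyclic C18 centre. Fallback, from 16 back to 18, with known chemistry: the two ring closures are separated. The first is run as a tin-ketyl reductive cyclisation (Bu3SnH, AIBN, PhH, 80 °C; β,β-coupling of enal and enone through an O-stannyl allylic radical), which after hydrolysis of the tin enolates should give the keto aldehyde 17, here isolated and freed from any C20 epimer. Compound 17 is then closed to 18 by a standard ketyl–olefin cyclisation (SmI2, HMPA, tBuOH, THF, −78 °C). This fallback passes only through compounds of the list (no new compound, F0).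

Step 15. What may go wrong: acylation between molecules at the free α-position of the furan, or acid-induced opening of the furan, in competition with the slow closure of a seven-membered ring. Fallback, from 22 back to 24: the acylium route is replaced by a Vilsmeier–Haack-type cyclisation. Acid 22 is coupled with Me2NH·HCl (EDC·HCl, HOBt, iPr2NEt, CH2Cl2) to the N,N-dimethylamide F1; POCl3 (1,2-dichloroethane, 60 °C) activates the amide and should cyclise it onto the furan 3-position to the cyclic iminium chloride F2; aqueous NaOAc hydrolyses F2 to the ketone 24.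

Step 10. What may go wrong: 1,2-addition to the ynal and its base-induced oligomerisation, or aldol closure of C8 onto C1 in the product. Fallback, from 15 back to 16: conjugate addition to the alkyne is replaced by vinylic substitution. Ynal 15 is treated with LiCl in AcOH (anti hydrochlorination) to give the (2Z)-β-chloro enal F3, and the sodium enolate of 12 (NaH, THF, −20 °C) should displace chloride from F3 by addition–elimination to give 16 (either alkene isomer serves in step 11).

Further compounds
F0 | step 11 | none | none
F1 | step 15 | N,N-dimethylamide of acid 22 (CONMe2 in place of CO2H at C16) | CC(=O)O[C@H]1C[C@@]23COC(=O)[C@]2(C(=O)OCC=C)CC(=O)[C@@H](c2ccco2)[C@@H]3[C@@](C)(CC(=O)N(C)C)[C@@H]1C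
F2 | step 15 | cyclic C16 N,N-dimethyliminium chloride (iminium analogue of ketone 24) | CC(=O)O[C@H]1C[C@@]23COC(=O)[C@]2(C(=O)OCC=C)CC(=O)[C@H]2c4occc4C(=[N+](C)C)C[C@@](C)([C@@H]1C)[C@@H]23.[Cl-]
F3 | step 10 | (2Z)-4-[(tert-butyldimethylsilyl)oxy]-3-chlorobut-2-enal | O=C/C=C(\Cl)CO[Si](C)(C)C(C)(C)C
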